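- A percentage point of excess was the unit I counted in, and my decision was whether the next run of this recipe could stay at 7.2 mM of racemization catalyst or should get Monday's 14 mM, twice as much.

all flasks: left-handed substrate 0.20 M; right-handed substrate 0.20 M

|  | partner | racemization catalyst | remark | time |
|---|---|---|---|---|
| Saturday's | 0.50 M (fed, over 6.0 min) | 7.2 mM | the very flask that is asked about, followed so far |  |
| Monday's | 0.50 M (fed, over 6.0 min) | 14 mM | run made earlier |  |
| flask | 0.500 M (fed, over 6.0 min) | 7.2 mM |  | 15 min |

| run | time / min | left-handed product / % | right-handed product / % |
|---|---|---|---|
| Saturday's | 0.417 | 0 | 0 |
| Saturday's | 1.00 | 1.5 | 0 |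
| Saturday's | 2.00 | 6.5 | 1.4 |
| Saturday's | 3.00 | 12.4 | 4.8 |
| Monday's | 4.00 | 16.4 | 4.8 |
| Monday's | 8.00 | 28.9 | 10.8 |
| Monday's | 12.0 | 31.5 | 9.7 |
| Monday's | 15.0 | 29.7 | 8.7 |

(scatter of a reading: 1 percentage point)

- left-handed product and right-handed product together, in percent of the left-handed substrate and right-handed substrate charged together, at 15 min
- excess of left-handed product over right-handed product in the product at 15 min
- whether the exchange between left-handed substrate and right-handed substrate keeps pace with the reaction: how far the product's excess at 15 min gets from its value without exchange to its value with instant exchange (above 80 % keeps pace, below 20 % hardly takes part, else lags behind)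

- partner is single-handed; left-handed substrate and right-handed substrate are mirror images of each other, charged as a racemate, each of them at the stated concentration
- steps under discussion: left-handed substrate + racemization catalyst <-> right-handed substrate + racemization catalyst; partner + right-handed substrate -> right-handed product; partner -> decomposed reagent; 2 partner -> homo dimer; partner + left-handed substrate -> left-handed product
- an excess is the difference of the two amounts in percent of their sum
- an excess is below zero if the other one leads
- the handed part of partner does not stay in what it makes, so the products of the two hands are mirror images too

- Summing Monday's four readings, I read left-handed product over right-handed product as 3.13, which I took as the selectivity factor.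
- From that ratio I made the even-mix excess, the product's excess while both substrates stay equal: the ratio less one, over the ratio plus one, or 51.6 %. Saturday's three readings with product gave 53.4 %, close to it.
- Next I tested Monday's flask for lag. Without exchange, its products at 15.0 min would have implied substrates that put the ratio of fresh product at 1.54 by then. Yet in Monday's flask the product read as made between 4.00 min and 15.0 min had a ratio of 3.41, higher than that, so, with differences of readings as coarse as these, I saw no lag within the scatter.
- Monday's readings gave no exchange time, so the margin at the lower catalyst charge remained a judgement. I committed to leaving the catalyst at 7.2 mM, with an excess near 51.6 %, a yield near Monday's late mean of 39.8 %, and an exchange that keeps pace.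
- The forecast gave 40 %, 48 % and lags behind, in its words “The exchange lags behind”, so mine differed from it on the excess and the pace.

    left-handed substrate + racemization catalyst ⇌ right-handed substrate + racemization catalyst, rate k1*[racemization catalyst]*[left-handed substrate] forward; the back reaction follows from the equilibrium constant (k = 31.0 M⁻¹ s⁻¹)
    partner + right-handed substrate → right-handed product (k = 0.00770 M⁻¹ s⁻¹)
    partner → decomposed reagent (k = 0.00810 s⁻¹)
    2 partner → homo dimer (k = 0.0190 M⁻¹ s⁻¹)
    partner + left-handed substrate → left-handed product (k = 0.0240 M⁻¹ s⁻¹)

- Saturday's flask gave 39.6 % at an excess of 51.3 %, and its exchange keeps pace, 99.0 % of the way, while the exchange relaxed with a half-life of 1.55 s at 15.0 min and left-handed substrate had a half-life of 5.8 min by its reaction with partner at 4.13 min, far longer. The even-mix excess of 51.6 % stands beside the 51.2 % of the neighbouring flask with 1.2 M of partner, where left-handed product reached 49.9 %.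

Readings and results are calculated from invented constants, noise included.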